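The data were generated by integration for substances that don't exist; scatter was added.

Thursday's last reading of monomer in chains, 0 %, cannot mean that none was ever made, because the same run read 6 % earlier while side product kept climbing. So I take side product to be a chain that has met one more free monomer, and I ask how the flasks below share out that fate.

in all of them: free monomer 20 mM

|  | transfer agent | initiator | temperature | remark | time |
|---|---|---|---|---|---|
| Thursday's | 2 mM | 0.50 mM | 68 °C | run made earlier |  |
| Wednesday's | 2 mM | 2 mM | 84 °C | run made earlier |  |
| ash | 2.00 mM | 1.0 mM | 90 °C |  | 2.0 min |
| cedar | 2.00 mM | 1.0 mM | 75 °C |  | 2.0 min |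
| maple | 2.00 mM | 1.0 mM |  | at 90 °C until 25 s, from then on at 60 °C | 2.0 min |
| elm | 2.00 mM | 1.0 mM | 60 °C |  | 2.0 min |

Thursday's run (percent of the free monomer charged)

| time / min | monomer in chains / % | side product / % | free monomer / % |
|---|---|---|---|
| 0.500 | 4 | 8 | 88 |
| 1.00 | 6 | 16 | 79 |
| 1.33 | 4 | 22 | 77 |
| 2.50 | 3 | 25 | 69 |
| 4.00 | 0 | 30 | 68 |

Wednesday's run (percent of the free monomer charged)

| time / s | monomer in chains / % | side product / % | free monomer / % |
|---|---|---|---|
| 10.0 | 27 | 7 | 66 |
| 20.0 | 35 | 13 | 52 |
| 30.0 | 44 | 19 | 44 |
| 50.0 | 46 | 27 | 26 |
| 80.0 | 50 | 27 | 20 |

(each reading ± 1.5 percentage points)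

1. the flask that comes out highest in share of monomer in chains in all that became monomer in chains or side product, or "all alike" when all lie within 1.5 percentage points (ash / cedar / maple / elm / all alike)
2. share of monomer in chains in all that became monomer in chains or side product, ash
3. share of monomer in chains in all that became monomer in chains or side product, cedar
4. share of monomer in chains in all that became monomer in chains or side product, maple
5. share of monomer in chains in all that became monomer in chains or side product, elm

- in percentages every species weighs as the free monomer in it: one side product counts as two
- a reading or a percentage of monomer in chains counts all its forms, free or not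

Side product weighs two in the percentages, so half of its percentage O once stood in chains, and the monomer that ever entered chains is U + O/2, with U the reading of monomer in chains. Multiplied by free monomer charged over initiator charged, the last rows read 6.00 on Thursday and 6.35 on Wednesday. I carry their mean, ν = 6.18, the chain yield per initiator, as a reading with its scatter.

Take the settings in turn. Initiator is the smallest charge of ash, cedar, maple and elm, the limiting reagent for chains. At 1.0 mM in ash, cedar, maple and elm, ν gives 6.18 mM of chains and leaves 13.8 mM of free monomer, more than the chains need to become side product, so by my sum these chains can be eaten to the end. On Wednesday's charge the same sum gives 12.4 mM against 7.65 mM, and chains stood at 50 %.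

Temperature and initiator changed together between the two runs, so ν of 6.00 at 68 °C and 6.35 at 84 °C cannot show what temperature does to ν by itself. Wednesday's side product reached 27 % by 50.0 s, sooner than Thursday's 25 % by 2.50 min, though initiator changed too. So I expect heat to hasten the eating and lower the share at a fixed time. Maple spends 95.0 s of its 120 s at 60 °C, so I place it near elm. My order is elm, maple, cedar, ash, with ash below Thursday's share of 10.7 % read at 2.50 min.

The forecast differs: it names ash, with 62 % for ash, 35 % for cedar, 52 % for maple and 13 % for elm, seeing chains as “strongly favoured by heat and initiator”.

The flasks give 6.18 % in ash, 23.8 % in cedar, 33.6 % in maple and 41.5 % in elm, so elm comes out highest.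

    free monomer + initiator → living end + monomer in chains (k = 40.0 /M/s, Ea = 56.0 kJ/mol)
    free monomer + living end → monomer in chains + living end, rate k2*[living end]*[free monomer] (k = 3.80 /M/s, Ea = 63.0 kJ/mol)
    living end + transfer agent → dead chain (kL = 7.80 /M/s, Ea = 50.0 kJ/mol)
    free monomer + monomer in chains → side product (k = 1.20 /M/s, Ea = 58.0 kJ/mol)
    crystals ⇌ monomer in chains, rate k5*(cs5 - [monomer in chains]) while solid is left; crystals form when [monomer in chains] > cs5 (solubility = 0.870 mM, k = 2.30 /s)
    (constants at 60 °C)

Maple at 2.00 min holds a chain yield of 6.70, against the 6.18 I carried, and its monomer in chains stands at 0.0272 % after 20.0 min. The neighbouring flask is maple with 2.5 mM of initiator. There ν gives 15.4 mM of chains against 4.56 mM of free monomer left, the reverse of maple. At 2.00 min the neighbouring flask holds a chain yield of 5.58, with 18.9 % free monomer and 58.4 % monomer in chains, and its share is 72.0 %.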